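**Plan**
Carotenoid numbering: ring C1 (gem-dimethyl) to C6, C5 the methyl carbinol, chain C7–C15, then C15'–C10' to the acid.
Retrosynthesis: cut C11=C12 (C15 dienal + C12 tetraenyl phosphonate), then C7=C8 (ring aldehyde + C5 phosphonate), then the ring bond C1–C6, which leads to an open-chain ketone with the carbon skeleton of linalool.
Enabling feature: in the trimethylcyclohexane ring the gem-dimethyl carbon C1 is bonded to the carbinol C6, and C6 lies between two oxygen-bearing carbons (C5, and C7 before the chain is built). C6 can therefore be the carbonyl of a 1,3-dioxan-5-one and C1 a tertiary radical made from a prenyl-type alkene.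
Forward: (R)-linalool → dioxanone → radical closure of the carbocycle (the only ring formed) → C7 aldehyde → C15 ester, alcohol, aldehyde → coupling with the C12 phosphonate made from the C10 dialdehyde → saponification.
Stereochemistry: C5 comes unchanged from (R)-linalool; C6 is set by C5 in the ring closure (cis-fused bicycle, hence the trans-5,6-diol); the seven E double bonds come from E-configured building blocks and from stabilised Wittig and phosphonate olefinations.

Key step: step 6

Remarks on the chemistry: the oxirane carbon of 2 and C2 of 3 and 4 are carried as epimer mixtures, because this carbon becomes the C6 carbonyl in step 4. Commercial 12 is an E/Z mixture at its trisubstituted double bond; its delocalised anion is expected to give mainly the 2E product.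

Step 1
Reactants: 1 (R)-linalool [(3R)-3,7-dimethylocta-1,6-dien-3-ol]
Product: 2 (2R)-6-methyl-2-(oxiran-2-yl)hept-5-en-2-ol (both epimers at the oxirane carbon)
Conditions: VO(acac)2 (3 mol %), t-BuOOH (1.5 equiv, decane solution), toluene, 0 °C to rt
Reagents that add atoms: tert-butyl hydroperoxide, CC(C)(C)OO
Why: Vanadium-catalysed hydroxyl-directed epoxidation, in which the tertiary allylic alcohol binds the vanadium peroxide and delivers oxygen to the adjacent vinyl group through a tight allylic transition state faster than to the remote trisubstituted alkene, the new oxirane centre forming as a harmless epimer mixture.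

Step 2
Reactants: 2 (2R)-6-methyl-2-(oxiran-2-yl)hept-5-en-2-ol
Product: 3 (3R)-3,7-dimethyloct-6-ene-1,2,3-triol (both epimers at C2)
Conditions: NaOH (1 M aq.), t-BuOH, 75 °C
Reagents that add atoms: water, O
Why: Base-mediated SN2 epoxide hydrolysis (directly or after Payne rearrangement), in which hydroxide attacks only the primary or secondary oxirane carbon, so the C–O bond of the tertiary carbinol is never broken and its R configuration is kept.

Step 3
Reactants: 3 (3R)-3,7-dimethyloct-6-ene-1,2,3-triol
Product: 4 (3R)-1-[(tert-butyldimethylsilyl)oxy]-3,7-dimethyloct-6-ene-2,3-diol (both epimers at C2)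
Conditions: TBSCl (1.05 equiv), imidazole, CH2Cl2, 0 °C
Reagents that add atoms: tert-butyldimethylsilyl chloride, CC(C)(C)[Si](C)(C)Cl
Why: Chemoselective silylation, the bulky silyl chloride reacting with the primary hydroxyl far faster than with the secondary and tertiary ones.

Step 4
Reactants: 4 (3R)-1-[(tert-butyldimethylsilyl)oxy]-3,7-dimethyloct-6-ene-2,3-diol
Product: 5 (3R)-1-[(tert-butyldimethylsilyl)oxy]-3-hydroxy-3,7-dimethyloct-6-en-2-one
Conditions: IBX (1.5 equiv), DMSO, rt to 40 °C
Reagents that add atoms: none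
Why: IBX oxidation of a secondary alcohol, which turns the secondary carbinol of a 1,2-diol into the α-hydroxy ketone without glycol cleavage, leaves the tertiary alcohol, silyl ether and alkene untouched and erases the C2 epimer mixture.

Step 5
Reactants: 5 (3R)-1-[(tert-butyldimethylsilyl)oxy]-3-hydroxy-3,7-dimethyloct-6-en-2-one; 6 2,2-dimethoxypropane
Product: 8 (4R)-2,2,4-trimethyl-4-(4-methylpent-3-en-1-yl)-1,3-dioxan-5-one, via dihydroxy ketone 7 (not isolated)
Conditions: CSA (10 mol %), MeOH, 0 °C to rt; evaporate; 6/acetone (1:1), rt; Et3N quench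
Reagents that add atoms: none
Why: Acid-catalysed silyl ether methanolysis followed by transacetalisation, in which the only diol left for 2,2-dimethoxypropane is the 1,3-pair flanking the ketone, so the 1,3-dioxan-5-one closes while the tertiary stereocentre, whose C–O bond is not touched, is kept.

Step 6
Reactants: 8 (4R)-2,2,4-trimethyl-4-(4-methylpent-3-en-1-yl)-1,3-dioxan-5-one
Product: 9 (4aS,8aR)-2,2,5,5,8a-pentamethylhexahydro-4H-1,3-benzodioxin-4a-ol (cis-fused; O5 and O7 bridged by the acetonide, C6 hydroxyl free)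
Conditions: Fe(acac)3 (1.0 equiv), PhSiH3 (2.5 equiv), EtOH (0.03 M), 60 °C, Ar
Reagents that add atoms: none
Why: The iron hydride made from Fe(acac)3, PhSiH3 and ethanol hands a hydrogen atom to the less substituted alkene carbon C2, so the radical is born at the tertiary C1 (Markovnikov selectivity, secured by radical stability). This nucleophilic radical attacks the carbonyl carbon C6, made electron-poor by the two α-oxygens, in a 6-exo-trig closure onto C=O that forms the carbocycle, and the oxygen-centred radical (or its iron-bound equivalent) is reduced by divalent iron to the alkoxide and protonated by ethanol before it can fragment. The closest known reaction type is the iron-hydride hydrogen-atom-transfer reductive cyclisation of alkene-tethered ketones to cis-fused bicyclic tertiary alcohols. The one new stereocentre, C6, is controlled by C5 through a chair transition state: the axial methyl on C1 pushes the C5 methyl equatorial and O5 axial, and the dioxanone ring keeps C7 gauche to O5 and thus equatorial, so the new C6–O bond ends axial and anti to O5. The step therefore needs cis ring fusion (O6 trans to O5, cis to the C5 methyl), which the acetonide bridge and the gem-dimethyl group together secure, since a trans-fused closure would place the C5 methyl 1,3-diaxial to a C1 methyl.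

Step 7
Reactants: 9 (4aS,8aR)-2,2,5,5,8a-pentamethylhexahydro-4H-1,3-benzodioxin-4a-ol
Product: 10 (1S,2R)-1-(hydroxymethyl)-2,6,6-trimethylcyclohexane-1,2-diol
Conditions: AcOH/H2O/THF (3:1:1), 40 °C
Reagents that add atoms: none
Why: Acid-catalysed acetal hydrolysis, which cleaves the crowded tetrasubstituted dioxane at the acetal carbon under mild aqueous acid, so no C–O bond at C5 or C6 is broken and both tertiary centres keep their configuration.

Step 8
Reactants: 10 (1S,2R)-1-(hydroxymethyl)-2,6,6-trimethylcyclohexane-1,2-diol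
Product: 11 (1R,2R)-1,2-dihydroxy-2,6,6-trimethylcyclohexane-1-carbaldehyde
Conditions: IBX (1.3 equiv), DMSO, rt
Reagents that add atoms: none
Why: IBX oxidation of a primary alcohol, in which only the primary hydroxyl can be oxidised, the vicinal tertiary diol is not cleaved, and the aldehyde has no α-hydrogen and so cannot epimerise.

Step 9
Reactants: 11 (1R,2R)-1,2-dihydroxy-2,6,6-trimethylcyclohexane-1-carbaldehyde; 12 triethyl 3-methyl-4-phosphonocrotonate [ethyl (2E)-4-(diethoxyphosphoryl)-3-methylbut-2-enoate]
Product: 13 ethyl (2E,4E)-5-[(1R,2R)-1,2-dihydroxy-2,6,6-trimethylcyclohexyl]-3-methylpenta-2,4-dienoate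
Conditions: 12 (2.0 equiv), LiN(SiMe3)2 (1.9 equiv), THF, −78 °C; then 11, −78 to 0 °C
Reagents that add atoms: none
Why: Horner–Wadsworth–Emmons olefination, in which the ester-stabilised allylic phosphonate anion is too weak a base to turn the tertiary hydroxyls into alkoxides, adds to the non-enolisable aldehyde and eliminates to the E C7=C8 bond under the usual thermodynamic control, any 2Z isomer being removed by chromatography.

Step 10
Reactants: 13 ethyl (2E,4E)-5-[(1R,2R)-1,2-dihydroxy-2,6,6-trimethylcyclohexyl]-3-methylpenta-2,4-dienoate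
Product: 14 (1R,2R)-1-[(1E,3E)-5-hydroxy-3-methylpenta-1,3-dien-1-yl]-2,6,6-trimethylcyclohexane-1,2-diol
Conditions: iBu2AlH (4.5 equiv), CH2Cl2, −78 °C; aq. KNaC4H4O6 (potassium sodium tartrate) work-up
Reagents that add atoms: none
Why: iBu2AlH reduction of a conjugated ester, the hydride reducing the ester carbonyl by 1,2-addition to the allylic alcohol at low temperature while the tertiary hydroxyls merely consume reagent as aluminium alkoxides.

Step 11
Reactants: 14 (1R,2R)-1-[(1E,3E)-5-hydroxy-3-methylpenta-1,3-dien-1-yl]-2,6,6-trimethylcyclohexane-1,2-diol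
Product: 15 (2E,4E)-5-[(1R,2R)-1,2-dihydroxy-2,6,6-trimethylcyclohexyl]-3-methylpenta-2,4-dienal
Conditions: activated MnO2 (20 equiv), CH2Cl2, rt, dark
Reagents that add atoms: none
Why: MnO2 allylic oxidation, which oxidises only the primary allylic alcohol to the dienal under neutral conditions, the tertiary alcohols being inert and the E,E geometry preserved.

Step 12
Reactants: 16 (2E,4E,6E)-2,7-dimethylocta-2,4,6-trienedial; 17 ethyl (triphenylphosphoranylidene)acetate
Product: 18 ethyl (2E,4E,6E,8E)-4,9-dimethyl-10-oxodeca-2,4,6,8-tetraenoate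
Conditions: 16 (2.0 equiv), 17 (1.0 equiv, slow addition), CH2Cl2, 0 °C to rt, dark
Reagents that add atoms: none
Why: Wittig reaction of a stabilised ylide, which gives the E alkene and, with the ylide in deficit against the symmetric dialdehyde, should stop after one olefination because the product aldehyde is more conjugated and less electrophilic.

Step 13
Reactants: 18 ethyl (2E,4E,6E,8E)-4,9-dimethyl-10-oxodeca-2,4,6,8-tetraenoate
Product: 19 ethyl (2E,4E,6E,8E)-10-hydroxy-4,9-dimethyldeca-2,4,6,8-tetraenoate
Conditions: NaBH4, MeOH/THF, −20 °C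
Reagents that add atoms: none
Why: Chemoselective NaBH4 reduction, borohydride reducing the conjugated aldehyde by 1,2-addition at low temperature and leaving the conjugated ester alone.

Step 14
Reactants: 19 ethyl (2E,4E,6E,8E)-10-hydroxy-4,9-dimethyldeca-2,4,6,8-tetraenoate
Product: 20 ethyl (2E,4E,6E,8E)-10-bromo-4,9-dimethyldeca-2,4,6,8-tetraenoate
Conditions: PBr3 (0.4 equiv), pyridine (cat.), Et2O, −20 to 0 °C, dark; used crude
Reagents that add atoms: phosphorus tribromide, BrP(Br)Br
Why: Bromination of a primary allylic alcohol with PBr3, the intermediate phosphite ester being displaced by bromide at the primary carbon at low temperature and the sensitive bromide being used at once.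

Step 15
Reactants: 20 ethyl (2E,4E,6E,8E)-10-bromo-4,9-dimethyldeca-2,4,6,8-tetraenoate
Product: 21 ethyl (2E,4E,6E,8E)-10-(diethoxyphosphoryl)-4,9-dimethyldeca-2,4,6,8-tetraenoate
Conditions: P(OEt)3 (neat, excess), 90 °C, Ar, dark
Reagents that add atoms: triethyl phosphite, CCOP(OCC)OCC
Why: Michaelis–Arbuzov reaction, the phosphite displacing the primary allylic bromide and the phosphonium intermediate losing bromoethane to give the phosphonate.

Step 16
Reactants: 15 (2E,4E)-5-[(1R,2R)-1,2-dihydroxy-2,6,6-trimethylcyclohexyl]-3-methylpenta-2,4-dienal; 21 ethyl (2E,4E,6E,8E)-10-(diethoxyphosphoryl)-4,9-dimethyldeca-2,4,6,8-tetraenoate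
Product: 22 ethyl (2E,4E,6E,8E,10E,12E,14E)-15-[(1R,2R)-1,2-dihydroxy-2,6,6-trimethylcyclohexyl]-4,9,13-trimethylpentadeca-2,4,6,8,10,12,14-heptaenoate
Conditions: 21 (1.3 equiv), NaN(SiMe3)2 (1.25 equiv), THF, −78 °C; then 15, −78 to 0 °C, dark
Reagents that add atoms: none
Why: Horner–Wadsworth–Emmons olefination, the delocalised phosphonate anion adding through its α-carbon to the dienal and eliminating to the E C11=C12 bond (the Z isomer is disfavoured by the clash of the C13 methyl with C10–H) while the tertiary hydroxyls stay protonated.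

Step 17
Reactants: 22 ethyl (2E,4E,6E,8E,10E,12E,14E)-15-[(1R,2R)-1,2-dihydroxy-2,6,6-trimethylcyclohexyl]-4,9,13-trimethylpentadeca-2,4,6,8,10,12,14-heptaenoate
Product: 23 (2E,4E,6E,8E,10E,12E,14E)-15-[(1R,2R)-1,2-dihydroxy-2,6,6-trimethylcyclohexyl]-4,9,13-trimethylpentadeca-2,4,6,8,10,12,14-heptaenoic acid [(5R,6R)-5,6-dihydroxy-5,6-dihydro-10'-apo-β-caroten-10'-oic acid]
Conditions: KOH (aq.), EtOH/THF, 40 °C, Ar, dark; then dilute HCl to pH 4–5, 0 °C
Reagents that add atoms: potassium hydroxide, [K+].[OH-]
Why: Ester saponification by acyl–oxygen cleavage with hydroxide, the polyene carboxylate and the tertiary diol being stable to aqueous base and the cold acidification to pH 4–5 avoiding ionisation of the allylic C6 hydroxyl.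

**Compound list**
1 | (R)-linalool, (3R)-3,7-dimethylocta-1,6-dien-3-ol | C=C[C@](C)(O)CCC=C(C)C | starting material
2 | (2R)-6-methyl-2-(oxiran-2-yl)hept-5-en-2-ol (oxirane epimers) | C1OC1[C@](C)(O)CCC=C(C)C | intermediate
3 | (3R)-3,7-dimethyloct-6-ene-1,2,3-triol (C2 epimers) | OCC(O)[C@](C)(O)CCC=C(C)C | intermediate
4 | (3R)-1-[(tert-butyldimethylsilyl)oxy]-3,7-dimethyloct-6-ene-2,3-diol (C2 epimers) | CC(C)(C)[Si](C)(C)OCC(O)[C@](C)(O)CCC=C(C)C | intermediate
5 | (3R)-1-[(tert-butyldimethylsilyl)oxy]-3-hydroxy-3,7-dimethyloct-6-en-2-one | CC(C)(C)[Si](C)(C)OCC(=O)[C@](C)(O)CCC=C(C)C | intermediate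
6 | 2,2-dimethoxypropane | COC(C)(C)OC | starting material
7 | (3R)-1,3-dihydroxy-3,7-dimethyloct-6-en-2-one | OCC(=O)[C@](C)(O)CCC=C(C)C | intermediate
8 | (4R)-2,2,4-trimethyl-4-(4-methylpent-3-en-1-yl)-1,3-dioxan-5-one | CC(C)=CCC[C@@]1(C)OC(C)(C)OCC1=O | intermediate
9 | (4aS,8aR)-2,2,5,5,8a-pentamethylhexahydro-4H-1,3-benzodioxin-4a-ol (cis-fused) | CC1(C)CCC[C@@]2(C)OC(C)(C)OC[C@@]12O | intermediate
10 | (1S,2R)-1-(hydroxymethyl)-2,6,6-trimethylcyclohexane-1,2-diol | OC[C@@]1(O)C(C)(C)CCC[C@@]1(C)O | intermediate
11 | (1R,2R)-1,2-dihydroxy-2,6,6-trimethylcyclohexane-1-carbaldehyde | O=C[C@@]1(O)C(C)(C)CCC[C@@]1(C)O | intermediate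
12 | triethyl 3-methyl-4-phosphonocrotonate, ethyl (2E)-4-(diethoxyphosphoryl)-3-methylbut-2-enoate | CCOC(=O)/C=C(C)/CP(=O)(OCC)OCC | starting material
13 | ethyl (2E,4E)-5-[(1R,2R)-1,2-dihydroxy-2,6,6-trimethylcyclohexyl]-3-methylpenta-2,4-dienoate | CCOC(=O)/C=C(C)/C=C/[C@@]1(O)C(C)(C)CCC[C@@]1(C)O | intermediate
14 | (1R,2R)-1-[(1E,3E)-5-hydroxy-3-methylpenta-1,3-dien-1-yl]-2,6,6-trimethylcyclohexane-1,2-diol | OC/C=C(C)/C=C/[C@@]1(O)C(C)(C)CCC[C@@]1(C)O | intermediate
15 | (2E,4E)-5-[(1R,2R)-1,2-dihydroxy-2,6,6-trimethylcyclohexyl]-3-methylpenta-2,4-dienal | O=C/C=C(C)/C=C/[C@@]1(O)C(C)(C)CCC[C@@]1(C)O | intermediate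
16 | (2E,4E,6E)-2,7-dimethylocta-2,4,6-trienedial | O=C/C(C)=C/C=C/C=C(C)/C=O | starting material
17 | ethyl (triphenylphosphoranylidene)acetate | CCOC(=O)C=P(c1ccccc1)(c1ccccc1)c1ccccc1 | starting material
18 | ethyl (2E,4E,6E,8E)-4,9-dimethyl-10-oxodeca-2,4,6,8-tetraenoate | CCOC(=O)/C=C/C(C)=C/C=C/C=C(C)/C=O | intermediate
19 | ethyl (2E,4E,6E,8E)-10-hydroxy-4,9-dimethyldeca-2,4,6,8-tetraenoate | CCOC(=O)/C=C/C(C)=C/C=C/C=C(C)/CO | intermediate
20 | ethyl (2E,4E,6E,8E)-10-bromo-4,9-dimethyldeca-2,4,6,8-tetraenoate | CCOC(=O)/C=C/C(C)=C/C=C/C=C(C)/CBr | intermediate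
21 | ethyl (2E,4E,6E,8E)-10-(diethoxyphosphoryl)-4,9-dimethyldeca-2,4,6,8-tetraenoate | CCOC(=O)/C=C/C(C)=C/C=C/C=C(C)/CP(=O)(OCC)OCC | intermediate
22 | ethyl (2E,4E,6E,8E,10E,12E,14E)-15-[(1R,2R)-1,2-dihydroxy-2,6,6-trimethylcyclohexyl]-4,9,13-trimethylpentadeca-2,4,6,8,10,12,14-heptaenoate | CC(/C=C/C=C(C)/C=C/[C@@]1(O)C(C)(C)CCC[C@@]1(C)O)=C\C=C\C=C(C)\C=C\C(=O)OCC | intermediate
23 | (2E,4E,6E,8E,10E,12E,14E)-15-[(1R,2R)-1,2-dihydroxy-2,6,6-trimethylcyclohexyl]-4,9,13-trimethylpentadeca-2,4,6,8,10,12,14-heptaenoic acid | CC(/C=C/C=C(C)/C=C/[C@@]1(O)C(C)(C)CCC[C@@]1(C)O)=C\C=C\C=C(C)\C=C\C(=O)O | target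

**Step count and risks**
Total step count: 17. Longest linear sequence: 13 steps (steps 1–11, 16 and 17, from 1); the C12 phosphonate 21 is made in 4 steps (12–15) from 16.

Steps most likely to fail:

1. Step 6. The crowded tertiary alkoxy radical may fragment by β-scission (toward the oxygen-stabilised C5 or back to C1), or the C1 radical may be reduced by iron hydride before it closes, so that ring-opened or merely hydrogenated material forms. The fallback sets out from 8 and returns at 9. The trisubstituted alkene is epoxidised with mCPBA (NaHCO3, CH2Cl2, 0 °C) to the epoxy dioxanone F1. Cp2TiCl, made in the flask from Cp2TiCl2 and Mn powder in THF, opens the oxirane homolytically at the tertiary carbon to the same C1 radical, which closes onto C6 while a second equivalent of trivalent titanium captures the oxygen as a titanium alkoxide, giving the bicyclic diol F2 with an extra hydroxyl on carotenoid C2. Only this secondary hydroxyl is converted (NaH, CS2, then MeI, THF) into the xanthate F3, and Barton–McCombie reduction (Bu3SnH, AIBN, toluene, 90 °C) removes it to give 9.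

2. Step 9. Alkoxide formation at the β-hydroxyl may trigger retro-aldol opening of the ring (C5–C6 cleavage), or an α-ketol ring expansion may set in, faster than the anion adds to the very hindered aldehyde. The fallback sets out from 11 and returns at 13. A Wittig reaction with the neutral stabilised ylide 1-(triphenylphosphoranylidene)propan-2-one (toluene, 80 °C, no added base) gives the dihydroxy enone F4. Once the aldehyde is gone the fragmentation path no longer exists, and Horner–Wadsworth–Emmons reaction of the methyl ketone with the pre-formed sodium salt of triethyl phosphonoacetate (NaH in slight deficit, THF, 0 °C to rt), followed by removal of the 2Z isomer, gives 13.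

3. Step 5. Closure of the strained tetrasubstituted dioxane is reversible and may stay incomplete, while the free dihydroxy ketone is ketalised at the carbonyl or isomerises under acid. The fallback sets out from 5 and returns at 10. HF·pyridine (THF, 0 °C) frees the dihydroxy ketone 7, which is bridged irreversibly under basic conditions with tBu2Si(OTf)2 and 2,6-lutidine (CH2Cl2, 0 °C) to the silylene-bridged ketone F5. The same Fe(acac)3/PhSiH3 ring closure then gives the bicyclic silylene F6, and HF·pyridine (THF, rt) releases triol 10.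

**Further compounds**
F1 | step 6 | (4R)-4-[2-(3,3-dimethyloxiran-2-yl)ethyl]-2,2,4-trimethyl-1,3-dioxan-5-one (oxirane epimers) | CC1(C)OC1CC[C@@]1(C)OC(C)(C)OCC1=O
F2 | step 6 | (4aS,8aR)-2,2,5,5,8a-pentamethylhexahydro-4H-1,3-benzodioxine-4a,6-diol (epimers at C6 of the benzodioxine) | CC1(C)C(O)CC[C@@]2(C)OC(C)(C)OC[C@@]12O
F3 | step 6 | O-[(4aS,8aR)-4a-hydroxy-2,2,5,5,8a-pentamethylhexahydro-4H-1,3-benzodioxin-6-yl] S-methyl carbonodithioate | CC1(C)C(OC(=S)SC)CC[C@@]2(C)OC(C)(C)OC[C@@]12O
F4 | step 9 | (3E)-4-[(1R,2R)-1,2-dihydroxy-2,6,6-trimethylcyclohexyl]but-3-en-2-one | CC(=O)/C=C/[C@@]1(O)C(C)(C)CCC[C@@]1(C)O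
F5 | step 5 | (4R)-2,2-di-tert-butyl-4-methyl-4-(4-methylpent-3-en-1-yl)-1,3,2-dioxasilinan-5-one | CC(C)=CCC[C@@]1(C)O[Si](OCC1=O)(C(C)(C)C)C(C)(C)C
F6 | step 5 | (4aS,8aR)-2,2-di-tert-butyl-5,5,8a-trimethylhexahydro-4H-benzo[d][1,3,2]dioxasilin-4a-ol | CC1(C)CCC[C@@]2(C)O[Si](OC[C@@]12O)(C(C)(C)C)C(C)(C)C
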